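(The numbers in the tables were generated by integration for an exercise.)

I follow the products. Eta is the flask itself, followed so far, and gamma is an earlier run with more precatalyst.

| flask | left-handed substrate | right-handed substrate | coupling partner | free catalyst | precatalyst | impurity | remark | time |
|---|---|---|---|---|---|---|---|---|
| eta | 21 mM | 21 mM | 46.2 mM | 92 µM | 0.21 mM | 23 µM | the very flask that is asked about, followed so far |  |
| gamma | 21 mM | 21 mM | 46.2 mM | 92 µM | 0.32 mM | 23 µM | run made earlier |  |
| flask | 21 mM | 21 mM | 46.2 mM | 92 µM | 0.21 mM | 23 µM |  | 10 min |

- eta (time / min: left-handed substrate / %, right-handed substrate / %): 0.167: 42.3, 49.2; 0.500: 37.8, 47.3; 0.833: 36.7, 45.5; 1.33: 35.9, 43.1; 2.00: 36.1, 40.3; 2.50: 36.9, 39.0; 3.00: 36.8, 38.6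
- gamma (time / min: left-handed substrate / %, right-handed substrate / %): 0.833: 35.4, 44.5; 1.33: 36.8, 41.4; 2.00: 37.1, 39.7; 3.00: 36.4, 38.8; 4.00: 38.2, 37.5; 6.00: 38.0, 38.1; 10.0: 37.2, 38.5

(readings scatter by 0.5 percentage points)

- free catalyst is single-handed; left-handed substrate and right-handed substrate are mirror images of each other, charged as a racemate, each of them at the stated concentration
- an excess is below zero if the other one leads

1. part of the left-handed substrate and right-handed substrate charged together that has reacted at 10 min
2. excess of left-handed product over right-handed product in the product at 10 min
3. excess of right-handed substrate over left-handed substrate among what is left of the two at 10 min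

The reacted part levels off in gamma at 24.3% by 10.0 min, and eta has reacted 24.6% at 3.00 min, so I expect about that for c, with the two substrates level and their excess near zero.

For the product I take two extremes. If the substrates never turned into each other, level substrates would mean level products, an excess of zero. But in eta the left-handed substrate, which lost more than the right-handed by the first reading, reads 35.9% and then 36.8% while the right-handed falls from 43.1% to 38.6%, so I take it that right-handed substrate is becoming left-handed. If that passage were instant, the substrates would stay equal and, assuming the products keep their hand, every moment would give the same split, the selectivity factor s read at the first reading: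

s = left-handed lost / right-handed lost = 9.63

excess = (s − 1)/(s + 1) = 81.2%

I call this the split excess. A lagging passage lowers the split of the moment: the left-handed substrate was 0.799 of the right-handed at 0.500 min, and with s as read that gap gives 77.0% for that moment. The right-handed loss in s is 0.8 percentage points against a scatter of 0.5 points, so s is rough, and I place the real flask near the split excess, on either side of that figure, and far from zero.

The forecast gives 24.3%, 0.5% and 0.1%, reasoning “with no net substrate racemization the products are equal too”.

The flask gives 24.1%, 83.5% and 0%.

    free catalyst → spent catalyst B (k = 0.0265 s⁻¹)
    coupling partner + precatalyst → racemization catalyst + spent reagent (k = 0.820 M⁻¹ s⁻¹)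
    free catalyst + impurity → spent catalyst A (k = 94100 M⁻¹ s⁻¹)
    left-handed substrate + racemization catalyst ⇌ right-handed substrate + racemization catalyst, rate k4*[racemization catalyst]*[left-handed substrate] forward; the back reaction follows from the equilibrium constant (k = 54.8 M⁻¹ s⁻¹)
    coupling partner + free catalyst + right-handed substrate → free catalyst + right-handed product (k = 400 M⁻² s⁻¹)
    coupling partner + free catalyst + left-handed substrate → free catalyst + left-handed product (k = 5240 M⁻² s⁻¹)

The substrates stand at 37.9% and 37.9% beside 22.1% left-handed and 1.99% right-handed product, and the excess lies 2.3 points above the split excess. Half of c times one plus the split excess gives 21.8% left-handed product here. The neighbouring flask with 0.058 mM of impurity reaches c of 13.9%, so the same reckoning gives 12.6%, and that flask holds 12.8% left-handed product at an excess of 84.7%.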